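## Structural features

The target is a 2,3-dihydro-1,4-benzodioxine: aromatic ring A is fused to the dioxane ring B and carries a methoxy group at C5 and an (E)-3-hydroxyprop-1-enyl chain at C7, while C2 (Cα) bears ring C, a 3,4-dihydroxy-5-methoxyphenyl group, and C3 (Cβ) bears a hydroxymethyl group (Cγ). The two ring B oxygens are not equivalent: O1, bonded to Cα, sits on the ring A carbon next to an aromatic C–H, whereas O4, bonded to Cβ, sits on the carbon flanked by the C5 methoxy group. Cα (S) and Cβ (R) are adjacent stereocentres with aryl and hydroxymethyl cis, the less stable arrangement, so they must be set under kinetic control and as one enantiomer. Fragile elements are the air-sensitive catechol of ring C, the cinnamyl alcohol (ionised by acid) and above all the Cα–O1 bond, a para-hydroxybenzyl aryl ether that can open to a quinone methide under base once the ring C phenol is free, or to a benzylic cation under acid, either of which would leak cis into trans. The real difficulty is therefore the combination of ring B regiochemistry, cis relative configuration and absolute configuration, not the carbon skeleton, which is two C6–C3 units joined only through oxygen. The key step exploits the 1,2-relationship between O4 on Cβ and the hydroxyl on Cγ: it is the trace of a Cβ–Cγ oxirane opened at Cβ by the ring A phenoxide oxygen next to the methoxy group, a 6-exo closure of ring B that inverts Cβ and frees the Cγ hydroxyl in one event.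

## Logic of the disconnections

13 to 12: the two C–H bonds of the allylic CH2OH are traced back to an ester carbonyl. The ester survives base, zerovalent palladium and acid, whereas the cinnamyl alcohol would not survive acid, so it is revealed last. The forward step must be a clean 1,2-reduction in the presence of three free hydroxyl groups and must avoid acid and base at Cα.

12 to 11: the two phenolic O–H bonds of ring C are traced back to O–CH2OCH3 acetals. The para oxygen of ring C must stay masked whenever a phenoxide is generated elsewhere in the molecule. The forward cleavage must be mild enough not to ionise Cα.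

11 to 10: the O4–Cβ bond is cut. This removes ring B and one stereocentre and leaves an acyclic aryl ether with a terminal oxirane. The forward step must attack Cβ and not Cγ, with inversion, so 10 needs (S) configuration at Cβ next to (S) at Cα.

10 to 9: the phenolic O–H of ring A is traced back to an allyl ether. O4 has to be blocked while O1 is attached to Cα, by a group that cannot migrate between the neighbouring oxygens. The forward deallylation must leave the oxirane alone; it is chosen so that it produces the phenoxide directly and runs into the ring closure.

9 to 5 and 8: the Cα–O1 bond is cut, the only link between the two aromatic halves. This gives two fragments of similar size, both derived from 1. The forward etherification must be an SN2 displacement at the benzylic carbinol with full inversion, so 5 must carry the opposite configuration at Cα (anti epoxy alcohol).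

5 to 4: the two C–O bonds of the oxirane are cut back to the vinyl group. The allylic hydroxyl directs a tartrate-controlled epoxidation that also resolves the racemate. The forward step must select the (S)-enantiomer of 4 and deliver oxygen anti to the carbinol substituent; at most half of 4 is usable.

4 to 2 and 3: the Cα–Cβ bond is cut. This reduces the C3 unit of ring C to an aldehyde and a vinyl nucleophile; no stereocontrol is asked of the forward addition.

2 to 1: the two O–CH2 acetal bonds are cut; the forward step is a double O-alkylation.

8 to 6 and 7: the side-chain C=C bond is cut. Installing the complete three-carbon chain before the coupling means no carbon–carbon bond has to be made after the stereocentres exist. The forward olefination must be E-selective and tolerate a free phenol.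

6 to 1: the O–allyl bond is cut. The forward alkylation must hit only the oxygen para to the formyl group, which fixes which ring A oxygen later becomes O4.

## Other disconnections considered

Alternative 1: The cut removes the Cα–Cβ bond and a Cγ–O bond, tracing ring B to the cis-2-aryl-3-aryloxyoxetane A3 and A3 to the ring C aldehyde A1 and the ring A aryl vinyl ether A2.
- Forward key step: a Paternò–Büchi photocycloaddition. The triplet n,π* state of A1 would add through oxygen to the terminal carbon of A2 and the 1,4-biradical would close to A3. Desilylation of the ring A silyl ether would then let the phenoxide open the oxetane at benzylic Cα with inversion (6-exo), releasing the Cγ hydroxyl.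
- In its favour: it is the most convergent plan, it makes the Cα–Cβ bond and both stereocentres from two achiral aromatic partners in one operation, and the pivalates of ring C would fall in the final hydride reduction. On that last point, the absence of an acidic deprotection, it is better than the chosen plan.
- Against it here: a photocycloaddition gives no control of absolute configuration, so A3 would be racemic and a resolution would have to be added. The cis/trans outcome would depend on biradical conformations and not on a stereospecific event. A trioxygenated benzaldehyde has a low-lying π,π* triplet and is a poor partner, and aryl esters invite photo-Fries chemistry. An oxetane is a far weaker electrophile than an oxirane, so activation strong enough to open it threatens SN1 scrambling at Cα. The side chain would still have to be grown from the benzylic silyl ether by oxidation, olefination and reduction.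
- Comparison: in mechanistic logic the two plans are equals (strain-release 6-exo opening with inversion, at Cα there and at Cβ here), and the alternative is shorter up to ring B. The chosen plan is preferred because its stereocentres come from a tartrate-controlled epoxidation and two stereospecific SN2 events, and because two steps follow ring closure instead of about four.

Alternative 2: The cut is the bond between O1 and ring A, tracing the cyclised acetal A6 to the bromo alcohol A5, in which O4 already links Cβ to a ring A made from 5-bromovanillin A4.
- Forward key step: an intramolecular Ullmann etherification. CuI (monovalent copper) with 1,10-phenanthroline and Cs2CO3 in hot toluene would couple the Cα alkoxide with the neighbouring aryl bromide.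
- In its favour: ring closure touches neither stereocentre, so the cis relationship is inherited from erythro A5 and could be checked before cyclisation. There is a single electrophilic site, so no exo/endo question arises. A4 is cheap and has the bromine on the correct carbon. On stereochemical security of the ring closure and on regiochemical unambiguity of the electrophile this plan is the better one.
- Against it here: the stereochemical problem is only moved into the preparation of enantiopure erythro A5. The aryl bromide is electron-rich and flanked by an alkoxy group, a slow partner for copper. A secondary benzylic alkoxide at high temperature is prone to oxidation to the ketone and to loss of bromine by reduction. The side chain is present only as a masked aldehyde, so acetal hydrolysis, olefination, desilylation, acetal removal on ring C and reduction would follow, about five steps against two, two of them acidic operations on the sensitive Cα ether.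
- Comparison: structurally it is the mirror image of the chosen plan (O4 attached first, O1 last) and equally sound in regiochemistry. Mechanistically its ring closure is safer in configuration but harsher in conditions. In step economy it is clearly longer.

Alternative 3: Both ring B bonds Cα–O1 and O4–aryl are cut, tracing the benzodioxane aldehyde A9 to the (2R,3R)-aryl epoxide A7 and the bromophenol A8.
- Forward key step: a domino sequence. The phenoxide of A8 would open A7 at benzylic Cα with inversion, and the liberated Cβ alkoxide would be arylated at the adjacent C–Br carbon under CuI catalysis with retention at Cβ.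
- In its favour: two C–O bonds and ring B would form in one flask. A7 would come from a Sharpless epoxidation of a cinnamyl alcohol run to full conversion, which is better in material economy than a kinetic resolution, and no Mitsunobu reaction is needed. The C–Br carbon is para to the formyl group and so activated.
- Against it here: the regiochemistry demands bromine between hydroxyl and methoxy (A8); the commodity isomer A4 would give ring B with O1 and O4 exchanged. Inversion at an electron-rich benzylic epoxide carbon must stay SN2 under hot basic conditions, and any SN1 character would give the trans isomer. An aldehyde must survive hot base and copper. Olefination, acidic removal of three acetals and reduction would follow ring closure, three steps against two.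
- Comparison: if A8 can be bought the overall length is about the same, so on step economy the plans are equal, and the domino is superior in bonds formed per operation. The chosen plan keeps the ring-closing SN2 event at a non-benzylic carbon and carries the finished side chain through, which is why it is preferred.

Key step: step 7

Remarks on the chemistry:
- Cα, Cβ and Cγ are used as defined above; benzodioxine locants put O1 on C2 (Cα) and the methoxy group at C5.
- The configurations were re-derived from the line notations: 5 is (αR,βS), 9 and 10 are (αS,βS), and 11, 12 and 13 are (αS,βR) with aryl and CH2OH cis. One inversion at Cα (step 6) and one at Cβ (step 7) connect them, and no structure needed correction.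
- The hand of the tartrate is not free. By the empirical facial rule of the Sharpless epoxidation, only the D-(−) series consumes the (S)-enantiomer of 4 and gives 5. The change of descriptor at Cα from S in that enantiomer to R in 5 is a change of priorities only.
- Design improvement: the free phenol 10 is generated as its phenoxide under the conditions that cyclise it, so it is never isolated.

Step 1
Reactants: 1 3,4-dihydroxy-5-methoxybenzaldehyde
Product: 2 3-methoxy-4,5-bis(methoxymethoxy)benzaldehyde
Conditions: MOMCl (2.6 equiv), i-Pr2NEt (3 equiv), CH2Cl2, 0 °C → rt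
Reagents that add atoms: chloromethyl methyl ether, COCCl
Why: Double O-alkylation of the phenols (Williamson-type acetal formation). The MOM ethers are inert to the Grignard reagent, the titanium epoxidation, the Mitsunobu reaction, zerovalent palladium and carbonate in methanol, and they keep the para oxygen of ring C from becoming a phenoxide in step 7.

Step 2
Reactants: 2 3-methoxy-4,5-bis(methoxymethoxy)benzaldehyde; 3 vinylmagnesium bromide
Product: 4 rac-1-[3-methoxy-4,5-bis(methoxymethoxy)phenyl]prop-2-en-1-ol
Conditions: THF, −78 → 0 °C; then aq NH4Cl
Reagents that add atoms: none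
Why: Grignard 1,2-addition to the aryl aldehyde forms the Cα–Cβ bond and gives the racemic secondary allylic alcohol; the acetal ethers do not react.

Step 3
Reactants: 4 rac-1-[3-methoxy-4,5-bis(methoxymethoxy)phenyl]prop-2-en-1-ol
Product: 5 (R)-[3-methoxy-4,5-bis(methoxymethoxy)phenyl][(2S)-oxiran-2-yl]methanol
Conditions: Ti(OiPr)4 (0.15 equiv), D-(−)-DIPT (0.2 equiv), t-BuOOH (0.45 equiv), 4 Å MS, CH2Cl2, −20 °C
Reagents that add atoms: tert-butyl hydroperoxide, CC(C)(C)OO
Why: Sharpless kinetic resolution. With (2S,3S)-diisopropyl tartrate the (S)-enantiomer of 4 is the fast one and is epoxidised on the face that gives the erythro (anti) epoxy alcohol, so Cβ (S) is set by the tartrate and Cα by selection of one enantiomer. Substoichiometric hydroperoxide leaves the (R)-alcohol, which is separated by chromatography.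

Step 4
Reactants: 1 3,4-dihydroxy-5-methoxybenzaldehyde
Product: 6 4-(allyloxy)-3-hydroxy-5-methoxybenzaldehyde
Conditions: allyl bromide (1.05 equiv), Li2CO3 (1.2 equiv), DMF, 45 °C
Reagents that add atoms: allyl bromide, C=CCBr
Why: Regioselective Williamson etherification. The weak base deprotonates only the hydroxyl para to the formyl group, so the allyl group goes on the oxygen flanked by methoxy and hydroxyl (the future O4), and an allyl group cannot migrate to the neighbouring oxygen.

Step 5
Reactants: 6 4-(allyloxy)-3-hydroxy-5-methoxybenzaldehyde; 7 methyl (triphenylphosphoranylidene)acetate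
Product: 8 methyl (E)-3-[4-(allyloxy)-3-hydroxy-5-methoxyphenyl]prop-2-enoate
Conditions: toluene, 80 °C
Reagents that add atoms: none
Why: Wittig olefination with a stabilised ylide gives the (E)-cinnamate and tolerates the free phenol; the temperature is far below that of an aryl allyl ether Claisen rearrangement.

Step 6
Reactants: 5 (R)-[3-methoxy-4,5-bis(methoxymethoxy)phenyl][(2S)-oxiran-2-yl]methanol; 8 methyl (E)-3-[4-(allyloxy)-3-hydroxy-5-methoxyphenyl]prop-2-enoate
Product: 9 methyl (E)-3-[4-(allyloxy)-3-methoxy-5-{(S)-[3-methoxy-4,5-bis(methoxymethoxy)phenyl][(2S)-oxiran-2-yl]methoxy}phenyl]prop-2-enoate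
Conditions: PPh3 (1.5 equiv), DIAD (1.5 equiv), THF, 0 °C → rt
Reagents that add atoms: none
Why: Mitsunobu etherification. The only free phenol of 8 displaces the activated Cα oxygen by SN2 with inversion (R to S at Cα), forming the Cα–O1 bond, while the oxirane is a spectator. Ionisation at Cα is disfavoured by the electron-withdrawing oxirane next to it and by the para acetal oxygen being twisted out of conjugation between two ortho substituents.

Step 7
Reactants: 9 methyl (E)-3-[4-(allyloxy)-3-methoxy-5-{(S)-[3-methoxy-4,5-bis(methoxymethoxy)phenyl][(2S)-oxiran-2-yl]methoxy}phenyl]prop-2-enoate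
Product: 11 methyl (E)-3-{(2S,3R)-3-(hydroxymethyl)-5-methoxy-2-[3-methoxy-4,5-bis(methoxymethoxy)phenyl]-2,3-dihydro-1,4-benzodioxin-7-yl}prop-2-enoate, via ring A phenol epoxide 10 (not isolated)
Conditions: Pd(PPh3)4 (5 mol %), K2CO3 (3 equiv), MeOH–THF, rt → 50 °C
Reagents that add atoms: none
Why: Zerovalent palladium ionises the aryl allyl ether to a π-allyl complex and the ring A phenoxide of 10, and methanol takes up the allyl unit as allyl methyl ether. The phenoxide oxygen next to the methoxy group then attacks the internal oxirane carbon Cβ from the side opposite its C–O bond, and the oxirane oxygen leaves onto Cγ as an alkoxide that methanol protonates. The closest known reaction type is the base-induced cyclisation of 2-(oxiranylmethoxy)phenols to 2-(hydroxymethyl)-1,4-benzodioxanes, here coupled to the carbonate/methanol palladium deallylation of aryl allyl ethers. Ring B closes in the 6-exo-tet mode. The new stereocentre Cβ is controlled by the (S) oxirane carbon of 10 and is inverted stereospecifically to R, which with Cα (S) from step 6 gives the cis ring. The step needs 6-exo over 7-endo selectivity: the collinear backside trajectory to Cβ is reachable through a six-membered transition state, whereas attack at Cγ would place the breaking C–O bond inside a forming seven-membered ring. The two ring A oxygens cannot be exchanged because O1 is already bonded to Cα, and intramolecularity lets the phenoxide outrun methoxide at the oxirane. The MOM ethers keep ring C from forming a para phenoxide that would expel O1 as a quinone methide.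

Step 8
Reactants: 11 methyl (E)-3-{(2S,3R)-3-(hydroxymethyl)-5-methoxy-2-[3-methoxy-4,5-bis(methoxymethoxy)phenyl]-2,3-dihydro-1,4-benzodioxin-7-yl}prop-2-enoate
Product: 12 methyl (E)-3-[(2S,3R)-2-(3,4-dihydroxy-5-methoxyphenyl)-3-(hydroxymethyl)-5-methoxy-2,3-dihydro-1,4-benzodioxin-7-yl]prop-2-enoate
Conditions: HCl (1 M in MeOH, from AcCl), 0 °C → rt
Reagents that add atoms: none
Why: Acid-catalysed acetal methanolysis of the two aryl MOM ethers. Dilute acid at or below room temperature is chosen so that the benzylic aryl ether at Cα is not ionised, and at this stage the side chain is still the acid-stable conjugated methyl ester, which methanol cannot transesterify to anything new.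

Step 9
Reactants: 12 methyl (E)-3-[(2S,3R)-2-(3,4-dihydroxy-5-methoxyphenyl)-3-(hydroxymethyl)-5-methoxy-2,3-dihydro-1,4-benzodioxin-7-yl]prop-2-enoate
Product: 13 (2S,3R)-2-(3,4-dihydroxy-5-methoxyphenyl)-3-(hydroxymethyl)-7-[(E)-3-hydroxyprop-1-en-1-yl]-5-methoxy-2,3-dihydro-1,4-benzodioxine
Conditions: i-Bu2AlH (6 equiv), THF–toluene, −78 → −20 °C; then aq KNaC4H4O6
Reagents that add atoms: none
Why: 1,2-Reduction of the α,β-unsaturated ester by i-Bu2AlH gives the (E)-allylic alcohol. Excess hydride first converts the three hydroxyl groups into aluminium alkoxides, the stereocentres are not touched, and the neutral tartrate work-up avoids acid and base at Cα.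

Compound list

1 | 3,4-dihydroxy-5-methoxybenzaldehyde (5-hydroxyvanillin) | COc1cc(C=O)cc(O)c1O | starting material
2 | 3-methoxy-4,5-bis(methoxymethoxy)benzaldehyde | COc1cc(C=O)cc(OCOC)c1OCOC | intermediate
3 | vinylmagnesium bromide | C=C[Mg]Br | starting material
4 | rac-1-[3-methoxy-4,5-bis(methoxymethoxy)phenyl]prop-2-en-1-ol | COc1cc(C(O)C=C)cc(OCOC)c1OCOC | intermediate
5 | (R)-[3-methoxy-4,5-bis(methoxymethoxy)phenyl][(2S)-oxiran-2-yl]methanol (anti; Cα R, Cβ S) | COc1cc([C@@H](O)[C@@H]2CO2)cc(OCOC)c1OCOC | intermediate
6 | 4-(allyloxy)-3-hydroxy-5-methoxybenzaldehyde | C=CCOc1c(O)cc(C=O)cc1OC | intermediate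
7 | methyl (triphenylphosphoranylidene)acetate | COC(=O)C=P(c1ccccc1)(c1ccccc1)c1ccccc1 | starting material
8 | methyl (E)-3-[4-(allyloxy)-3-hydroxy-5-methoxyphenyl]prop-2-enoate | COC(=O)/C=C/c1cc(O)c(OCC=C)c(OC)c1 | intermediate
9 | methyl (E)-3-[4-(allyloxy)-3-methoxy-5-{(S)-[3-methoxy-4,5-bis(methoxymethoxy)phenyl][(2S)-oxiran-2-yl]methoxy}phenyl]prop-2-enoate (Cα S, Cβ S) | COc1cc([C@H](Oc2cc(/C=C/C(=O)OC)cc(OC)c2OCC=C)[C@@H]2CO2)cc(OCOC)c1OCOC | intermediate
10 | methyl (E)-3-[4-hydroxy-3-methoxy-5-{(S)-[3-methoxy-4,5-bis(methoxymethoxy)phenyl][(2S)-oxiran-2-yl]methoxy}phenyl]prop-2-enoate (Cα S, Cβ S; formed and consumed in step 7) | COc1cc([C@H](Oc2cc(/C=C/C(=O)OC)cc(OC)c2O)[C@@H]2CO2)cc(OCOC)c1OCOC | intermediate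
11 | methyl (E)-3-{(2S,3R)-3-(hydroxymethyl)-5-methoxy-2-[3-methoxy-4,5-bis(methoxymethoxy)phenyl]-2,3-dihydro-1,4-benzodioxin-7-yl}prop-2-enoate (2,3-cis) | COc1cc([C@@H]2Oc3cc(/C=C/C(=O)OC)cc(OC)c3O[C@@H]2CO)cc(OCOC)c1OCOC | intermediate
12 | methyl (E)-3-[(2S,3R)-2-(3,4-dihydroxy-5-methoxyphenyl)-3-(hydroxymethyl)-5-methoxy-2,3-dihydro-1,4-benzodioxin-7-yl]prop-2-enoate (2,3-cis) | COc1cc([C@@H]2Oc3cc(/C=C/C(=O)OC)cc(OC)c3O[C@@H]2CO)cc(O)c1O | intermediate
13 | (2S,3R)-2-(3,4-dihydroxy-5-methoxyphenyl)-3-(hydroxymethyl)-7-[(E)-3-hydroxyprop-1-en-1-yl]-5-methoxy-2,3-dihydro-1,4-benzodioxine (2,3-cis) | COc1cc([C@@H]2Oc3cc(/C=C/CO)cc(OC)c3O[C@@H]2CO)cc(O)c1O | target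

Total step count: 9. Longest linear sequence: 7 steps (steps 1, 2, 3, 6, 7, 8, 9); the ring A branch (steps 4 and 5) joins at step 6.

Least certain steps

Step 7 (key step). What may go wrong:
- competing attack of the phenoxide on the unhindered terminal carbon Cγ (7-endo);
- slow closure by the doubly ortho-substituted phenoxide, allowing intermolecular methanolysis of the oxirane.

Fallback, from 9 back to 11, closing the same bond by a different activation:
- The oxirane of 9 is opened at Cγ with CsO2CCMe3 and Me3CCO2H in DMF at 60 °C to give the Cβ-hydroxy Cγ-pivalate F1.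
- The allyl group is removed under neutral conditions (Pd(PPh3)4, morpholine, THF) to give the phenol F2.
- An intramolecular Mitsunobu etherification (PPh3, DIAD, THF) displaces the activated Cβ oxygen with inversion; this has only one electrophilic carbon and gives the cis pivalate F3.
- NaOMe in MeOH removes the pivalate and the route is rejoined at 11.

Step 6. What may go wrong:
- partial ionisation of the oxyphosphonium intermediate at the benzylic Cα, eroding the inversion and later giving trans material;
- sluggish attack by the ortho-substituted phenol, so that the hydrazide is alkylated instead.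

Fallback, from 2 back to 9, replacing the Mitsunobu inversion by a phenoxide opening of an aryl epoxide followed by an inverting epoxide relay:
- Wittig olefination of 2 with 7 gives the ring C cinnamate F4.
- i-Bu2AlH reduction gives the cinnamyl alcohol F5.
- Sharpless epoxidation with D-(−)-diisopropyl tartrate, run to full conversion, gives the (2R,3R)-epoxy alcohol F6.
- t-BuMe2SiCl and imidazole give the silyl ether F7.
- The phenoxide of 8 (Cs2CO3, DMF, 60 °C) opens F7 at the benzylic carbon with inversion to give the (αS,βR) hydroxy ether F8.
- MsCl and Et3N give the mesylate F9.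
- Bu4NF removes the silyl group and the Cγ alkoxide displaces the mesylate with inversion at Cβ, giving 9.

Step 3. What may go wrong:
- insufficient rate difference between the enantiomers of this hindered, electron-rich aryl vinyl carbinol, so that the epoxy alcohol is formed with inadequate enantiomeric and diastereomeric purity;
- the ceiling of half the material.

Fallback, from 4 back to 5, separating resolution from epoxidation:
- 4 is first resolved with L-(+)-diisopropyl tartrate, Ti(OiPr)4 and t-BuOOH, run past half conversion. The (R)-enantiomer is consumed and the slow-reacting (S)-allylic alcohol F10 is recovered; its enantiomeric purity can be driven up by conversion.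
- F10 is then epoxidised in the matched sense with D-(−)-diisopropyl tartrate to full conversion, giving 5.

Step 8. What may go wrong:
- acid-promoted ionisation of the Cα–O1 bond once the para oxygen of ring C is unmasked, with re-closure to the trans ring or capture of the cation by methanol.

Fallback, from 11 back to 13, reversing the last two operations and removing the acetals without protic acid:
- 11 is first reduced with i-Bu2AlH to the bis-MOM allylic diol F11.
- The aryl MOM ethers are then cleaved by silyl transfer with Me3SiOTf and 2,2′-bipyridyl in CH3CN at 0 °C, followed by water. This hydrolyses the transient silyl ethers and gives 13 directly.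

## Further compounds

F1 | step 7 | methyl (E)-3-[4-(allyloxy)-3-{(1S,2S)-2-hydroxy-1-[3-methoxy-4,5-bis(methoxymethoxy)phenyl]-3-(pivaloyloxy)propoxy}-5-methoxyphenyl]prop-2-enoate | COc1cc([C@H](Oc2cc(/C=C/C(=O)OC)cc(OC)c2OCC=C)[C@@H](O)COC(=O)C(C)(C)C)cc(OCOC)c1OCOC
F2 | step 7 | methyl (E)-3-[4-hydroxy-3-{(1S,2S)-2-hydroxy-1-[3-methoxy-4,5-bis(methoxymethoxy)phenyl]-3-(pivaloyloxy)propoxy}-5-methoxyphenyl]prop-2-enoate | COc1cc([C@H](Oc2cc(/C=C/C(=O)OC)cc(OC)c2O)[C@@H](O)COC(=O)C(C)(C)C)cc(OCOC)c1OCOC
F3 | step 7 | methyl (E)-3-{(2S,3R)-5-methoxy-2-[3-methoxy-4,5-bis(methoxymethoxy)phenyl]-3-[(pivaloyloxy)methyl]-2,3-dihydro-1,4-benzodioxin-7-yl}prop-2-enoate (2,3-cis) | COc1cc([C@@H]2Oc3cc(/C=C/C(=O)OC)cc(OC)c3O[C@@H]2COC(=O)C(C)(C)C)cc(OCOC)c1OCOC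
F4 | step 6 | methyl (E)-3-[3-methoxy-4,5-bis(methoxymethoxy)phenyl]prop-2-enoate | COC(=O)/C=C/c1cc(OC)c(OCOC)c(OCOC)c1
F5 | step 6 | (E)-3-[3-methoxy-4,5-bis(methoxymethoxy)phenyl]prop-2-en-1-ol | OC/C=C/c1cc(OC)c(OCOC)c(OCOC)c1
F6 | step 6 | {(2R,3R)-3-[3-methoxy-4,5-bis(methoxymethoxy)phenyl]oxiran-2-yl}methanol | OC[C@H]1O[C@@H]1c1cc(OC)c(OCOC)c(OCOC)c1
F7 | step 6 | tert-butyl({(2R,3R)-3-[3-methoxy-4,5-bis(methoxymethoxy)phenyl]oxiran-2-yl}methoxy)dimethylsilane | CC(C)(C)[Si](C)(C)OC[C@H]1O[C@@H]1c1cc(OC)c(OCOC)c(OCOC)c1
F8 | step 6 | methyl (E)-3-[4-(allyloxy)-3-{(1S,2R)-3-(tert-butyldimethylsilyloxy)-2-hydroxy-1-[3-methoxy-4,5-bis(methoxymethoxy)phenyl]propoxy}-5-methoxyphenyl]prop-2-enoate | COc1cc([C@H](Oc2cc(/C=C/C(=O)OC)cc(OC)c2OCC=C)[C@H](O)CO[Si](C)(C)C(C)(C)C)cc(OCOC)c1OCOC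
F9 | step 6 | methyl (E)-3-[4-(allyloxy)-3-{(1S,2R)-3-(tert-butyldimethylsilyloxy)-1-[3-methoxy-4,5-bis(methoxymethoxy)phenyl]-2-(methylsulfonyloxy)propoxy}-5-methoxyphenyl]prop-2-enoate | COc1cc([C@H](Oc2cc(/C=C/C(=O)OC)cc(OC)c2OCC=C)[C@H](OS(C)(=O)=O)CO[Si](C)(C)C(C)(C)C)cc(OCOC)c1OCOC
F10 | step 3 | (S)-1-[3-methoxy-4,5-bis(methoxymethoxy)phenyl]prop-2-en-1-ol | COc1cc([C@@H](O)C=C)cc(OCOC)c1OCOC
F11 | step 8 | (2S,3R)-3-(hydroxymethyl)-7-[(E)-3-hydroxyprop-1-en-1-yl]-5-methoxy-2-[3-methoxy-4,5-bis(methoxymethoxy)phenyl]-2,3-dihydro-1,4-benzodioxine (2,3-cis) | COc1cc([C@@H]2Oc3cc(/C=C/CO)cc(OC)c3O[C@@H]2CO)cc(OCOC)c1OCOC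
A1 | alternative 1 | 3-methoxy-4,5-bis(pivaloyloxy)benzaldehyde | COc1cc(C=O)cc(OC(=O)C(C)(C)C)c1OC(=O)C(C)(C)C
A2 | alternative 1 | tert-butyl{[3-(tert-butyldimethylsilyloxy)-4-(ethenyloxy)-5-methoxyphenyl]methoxy}dimethylsilane | C=COc1c(OC)cc(CO[Si](C)(C)C(C)(C)C)cc1O[Si](C)(C)C(C)(C)C
A3 | alternative 1 | (2R,3R)-3-{2-(tert-butyldimethylsilyloxy)-4-[(tert-butyldimethylsilyloxy)methyl]-6-methoxyphenoxy}-2-[3-methoxy-4,5-bis(pivaloyloxy)phenyl]oxetane (2,3-cis) | COc1cc([C@@H]2[C@H](Oc3c(OC)cc(CO[Si](C)(C)C(C)(C)C)cc3O[Si](C)(C)C(C)(C)C)CO2)cc(OC(=O)C(C)(C)C)c1OC(=O)C(C)(C)C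
A4 | alternative 2 | 3-bromo-4-hydroxy-5-methoxybenzaldehyde (5-bromovanillin) | COc1cc(C=O)cc(Br)c1O
A5 | alternative 2 | (1S,2R)-2-[2-bromo-4-(dimethoxymethyl)-6-methoxyphenoxy]-3-(tert-butyldimethylsilyloxy)-1-[3-methoxy-4,5-bis(methoxymethoxy)phenyl]propan-1-ol (erythro) | COc1cc([C@H](O)[C@@H](CO[Si](C)(C)C(C)(C)C)Oc2c(Br)cc(C(OC)OC)cc2OC)cc(OCOC)c1OCOC
A6 | alternative 2 | (2S,3R)-3-[(tert-butyldimethylsilyloxy)methyl]-7-(dimethoxymethyl)-5-methoxy-2-[3-methoxy-4,5-bis(methoxymethoxy)phenyl]-2,3-dihydro-1,4-benzodioxine (2,3-cis) | COc1cc([C@@H]2Oc3cc(C(OC)OC)cc(OC)c3O[C@@H]2CO[Si](C)(C)C(C)(C)C)cc(OCOC)c1OCOC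
A7 | alternative 3 | (2R,3R)-2-[(methoxymethoxy)methyl]-3-[3-methoxy-4,5-bis(methoxymethoxy)phenyl]oxirane | COCOC[C@H]1O[C@@H]1c1cc(OC)c(OCOC)c(OCOC)c1
A8 | alternative 3 | 4-bromo-3-hydroxy-5-methoxybenzaldehyde | COc1cc(C=O)cc(O)c1Br
A9 | alternative 3 | (2S,3R)-5-methoxy-3-[(methoxymethoxy)methyl]-2-[3-methoxy-4,5-bis(methoxymethoxy)phenyl]-2,3-dihydro-1,4-benzodioxine-7-carbaldehyde (2,3-cis) | COc1cc([C@@H]2Oc3cc(C=O)cc(OC)c3O[C@@H]2COCOC)cc(OCOC)c1OCOC
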